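**Retrosynthetic overview**

1. Target ⇐ its 3-deacylated 1,2,3-triol by site-selective benzoylation of the allylic C3–OH; that triol ⇐ a cyclohexa-2,4-dienol by hydroxyl-directed syn-dihydroxylation (C2 and C3 set from C1).
2. The dienol (tertiary C1–OH, trans C6–OBz) ⇐ an enantioenriched o-quinol by hydroxyl-directed 1,2-reduction (C6 set from C1) and benzoylation.
3. Key disconnection: the o-quinol ⇐ achiral 2-hydroxybenzyl benzoate by catalytic enantioselective oxidative dearomatisation, in which the neighbouring benzoate forms the C1–O bond; aromaticity is broken and the first stereocentre is set in the same event.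
4. 2-Hydroxybenzyl benzoate ⇐ salicyl alcohol + benzoic acid.
5. Rings: no ring is built. The carbocycle is the benzene ring of salicyl alcohol (dearomatised in step 2, then oxygenated); the three phenyl rings arrive intact with the benzoyl groups.

Assumption: the (R,R)-iodoarene catalyst is taken to give the (S)-o-quinol 5; if the sense of induction is the reverse, the (S,S)-catalyst is used and nothing else changes.

Ring numbering in all names: C1 = carbon bearing OH and CH2OBz, C2 = CH(OH), C3 = CH(OBz), C4=C5, C6 = CH(OBz). The C1 descriptor changes from S (5, 6, 8) to R (10, 11) only because CIP priorities change when C2 becomes oxygenated.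

**Step 1**
Reactants: 1 salicyl alcohol (2-hydroxybenzyl alcohol); 2 benzoic acid
Product: 3 2-hydroxybenzyl benzoate
Conditions: PPh3, DIAD, THF, 0 °C to rt
Reagents that add atoms: benzoic acid (compound 2), OC(=O)c1ccccc1
Why: Mitsunobu esterification, in which the benzylic alcohol is activated as its oxyphosphonium salt and displaced by benzoate, which as the far stronger acid outcompetes the phenol as pronucleophile, so the phenolic OH stays free; no stereocentre.

**Step 2**
Reactants: 3 2-hydroxybenzyl benzoate
Product: 6 [(1S,6R)-1,6-dihydroxycyclohexa-2,4-dien-1-yl]methyl benzoate (the two OH groups trans; C6–OH cis to CH2OBz), via spiro-dioxolanylium cation 4 (not isolated), via o-quinol 5 (not isolated)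
Conditions: (R,R)-2-iodo-1,3-bis[1-(mesitylcarbamoyl)ethoxy]benzene (10 mol %), mCPBA (1.05 equiv), H2O (3 equiv), CH2Cl2–HFIP 4:1 (0.02 M), −20 °C; then MeCN–AcOH, Me4NBH(OAc)3 (5 equiv), −40 to −20 °C; aq. NaHCO3 work-up
Reagents that add atoms: water, O; 3-chloroperbenzoic acid, OOC(=O)c1cccc(Cl)c1 (terminal oxidant; its oxygen reaches the product through the iodine-bound hydroxide/water pool)
Why: Proposed new method: mCPBA oxidises the chiral iodoarene to a trivalent-iodine species that binds the phenol oxygen, the carbonyl oxygen of the neighbouring benzoate then attacks the CH2-bearing ortho carbon in 5-exo fashion as the iodoarene leaves (this C–O bond formation inside the chiral ligand sphere sets C1 and breaks aromaticity), water opens the resulting 2-phenyl-1,3-dioxolan-2-ylium ion 4 at its cationic carbon and the ortho-acid collapses to tertiary alcohol plus primary benzoate 5, the closest known reaction types being the Kita–Ishihara enantioselective dearomative spirolactonisation of phenols and naphthols with this catalyst class and Woodward–Prévost acyloxonium capture; the cold, dilute o-quinol is then reduced before it can dimerise by Evans–Saksena hydroxyl-directed reduction, in which boron bound to the tertiary C1–OH delivers hydride to the same face of the C6 carbonyl and so gives the trans-1,6-diol.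

**Step 3**
Reactants: 6 [(1S,6R)-1,6-dihydroxycyclohexa-2,4-dien-1-yl]methyl benzoate; 7 benzoyl chloride
Product: 8 [(1S,6R)-6-(benzoyloxy)-1-hydroxycyclohexa-2,4-dien-1-yl]methyl benzoate
Conditions: BzCl (1.2 equiv), pyridine, DMAP (5 mol %), CH2Cl2, 0 °C
Reagents that add atoms: benzoyl chloride (compound 7), O=C(Cl)c1ccccc1
Why: Einhorn-type nucleophile-catalysed acylation in which only the secondary allylic C6–OH reacts, the tertiary C1–OH being too hindered; retention at C6, and the C6–OH is removed as a competing hydrogen-bond donor for step 4.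

**Step 4**
Reactants: 8 [(1S,6R)-6-(benzoyloxy)-1-hydroxycyclohexa-2,4-dien-1-yl]methyl benzoate
Product: 10 [(1R,2R,3R,6R)-6-(benzoyloxy)-1,2,3-trihydroxycyclohex-4-en-1-yl]methyl benzoate (1-OH, 2-OH and 3-OH all cis; 6-OBz on the other face), via osmate ester 9 (not isolated)
Conditions: OsO4 (1.05 equiv), TMEDA (1.1 equiv), CH2Cl2, −78 °C; then HCl, MeOH, rt
Reagents that add atoms: osmium tetroxide, O=[Os](=O)(=O)=O
Why: Donohoe hydroxyl-directed dihydroxylation, in which OsO4·TMEDA is hydrogen-bonded by the tertiary C1–OH and adds to the adjacent C2=C3 bond on the OH face (also the open face, anti to CH2OBz and to the C6 benzoate), setting C2 and C3 cis to the C1–OH while C4=C5 next to the non-donor, electron-withdrawing benzoate is left, and acid methanolysis then releases the diol from the hexavalent-osmium glycolate 9.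

**Step 5**
Reactants: 10 [(1R,2R,3R,6R)-6-(benzoyloxy)-1,2,3-trihydroxycyclohex-4-en-1-yl]methyl benzoate; 7 benzoyl chloride
Product: 11 [(1R,2R,3R,6R)-3,6-bis(benzoyloxy)-1,2-dihydroxycyclohex-4-en-1-yl]methyl benzoate (CNP0128482.3)
Conditions: BzCl (1.1 equiv), pyridine, CH2Cl2, −40 to 0 °C
Reagents that add atoms: benzoyl chloride (compound 7), O=C(Cl)c1ccccc1
Why: Site-selective Einhorn benzoylation, in which the allylic, unhindered C3–OH is acylated while the C2–OH (flanked by the quaternary C1 and by C3) and the tertiary C1–OH stay free; no stereocentre is touched.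

**Compound list**

1 | salicyl alcohol (2-hydroxybenzyl alcohol) | OCc1ccccc1O | starting material
2 | benzoic acid | OC(=O)c1ccccc1 | starting material
3 | 2-hydroxybenzyl benzoate | O=C(OCc1ccccc1O)c1ccccc1 | intermediate
4 | (S)-2-phenyl-spiro[1,3-dioxolan-2-ylium-4,1'-cyclohexa-2',4'-dien]-6'-one cation (3-chlorobenzoate counter-ion) | [O+]1=C(c2ccccc2)OC[C@]13C=CC=CC3=O | intermediate (not isolated)
5 | (S)-(1-hydroxy-6-oxocyclohexa-2,4-dien-1-yl)methyl benzoate (o-quinol) | O=C(OC[C@@]1(O)C=CC=CC1=O)c1ccccc1 | intermediate (not isolated)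
6 | [(1S,6R)-1,6-dihydroxycyclohexa-2,4-dien-1-yl]methyl benzoate | O=C(OC[C@@]1(O)C=CC=C[C@H]1O)c1ccccc1 | intermediate
7 | benzoyl chloride | O=C(Cl)c1ccccc1 | starting material
8 | [(1S,6R)-6-(benzoyloxy)-1-hydroxycyclohexa-2,4-dien-1-yl]methyl benzoate | O=C(OC[C@@]1(O)C=CC=C[C@H]1OC(=O)c1ccccc1)c1ccccc1 | intermediate
9 | osmate ester of 10: dioxo-osmium (hexavalent) 2,3-glycolate chelated by TMEDA, on the C1–OH face | O=C(OC[C@@]1(O)[C@H](O2)[C@H](O[Os-2]23(=O)(=O)[N+](C)(C)CC[N+]3(C)C)C=C[C@H]1OC(=O)c1ccccc1)c1ccccc1 | intermediate (not isolated)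
10 | [(1R,2R,3R,6R)-6-(benzoyloxy)-1,2,3-trihydroxycyclohex-4-en-1-yl]methyl benzoate | O=C(OC[C@@]1(O)[C@H](O)[C@H](O)C=C[C@H]1OC(=O)c1ccccc1)c1ccccc1 | intermediate
11 | [(1R,2R,3R,6R)-3,6-bis(benzoyloxy)-1,2-dihydroxycyclohex-4-en-1-yl]methyl benzoate | O=C(OC[C@@]1(O)[C@H](O)[C@H](OC(=O)c2ccccc2)C=C[C@H]1OC(=O)c1ccccc1)c1ccccc1 | target

**Step count and risk**

Total steps: 5. Longest linear sequence: 5 (1 → 3 → 6 → 8 → 10 → 11).

Most likely to fail, in order:

Step 2 (dearomatisation/reduction). The enantioselective benzoate-assisted dearomatisation is unprecedented; the sense and level of induction are unknown. Para attack by external nucleophiles and dimerisation of 5 compete, which is why the reaction is run cold and dilute and 5 is reduced in the same flask. Diol 6 reverts to 3 with acid and is handled on base-washed silica. Fallback, setting out from 3 and coming back at 8: the dearomatisation is run without a chiral catalyst and the enantiomers are separated at the benzoylation. With PhI(OAc)2 in HFIP–H2O at −20 °C, 3 follows the same anchimeric path to racemic material, that is 4 together with the enantiomeric spiro-dioxolanylium cation F1 and, after hydrolysis, 5 together with the enantiomeric o-quinol F2. The same in-flask Me4NBH(OAc)3 reduction gives 6 together with the enantiomeric trans-diol F3. Kinetic-resolution benzoylation of this racemate (BzCl 0.55 equiv, Et3N, 0.5 mol % 1-methyl-2-(isoindolin-2-ylmethyl)pyrrolidine used as whichever enantiomer delivers 8, CH2Cl2, −78 °C) acylates only (1S,6R)-6 and gives 8 directly, leaving F3 behind. This replaces steps 2 and 3 at the cost of half the material.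

Step 4 (directed dihydroxylation). Osmylation could go to C4=C5 instead of C2=C3, or benzoates could migrate during osmate cleavage. Fallback, setting out from 8 and coming back at 11: the C2/C3 oxygens are brought in by epoxide chemistry with two inversions. VO(acac)2/t-BuOOH (CH2Cl2, 0 °C) epoxidises 8 at C2=C3 on the face of the C1–OH to give the syn-epoxy alcohol F4. Dilute HClO4 in THF–H2O at 0 °C opens the vinyl epoxide at the allylic C3 with inversion to give the 2,3-trans triol F5 (the C3 epimer of 10). The cis C1/C2 diol is tied up in the flask with PhB(OH)2 (toluene, MgSO4) as the cyclic phenylboronate F6, which also blocks epoxide re-closure. Mitsunobu reaction of the remaining allylic C3–OH with benzoic acid 2 (PPh3, DIAD, THF) installs the benzoate with a second inversion to give the boronate-protected target F7, and exchange with pinacol frees 11. This path also makes step 5 unnecessary.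

Step 5 (site-selective benzoylation). The C2 ester or the 2,3-dibenzoate could form. Fallback, setting out from 10 and coming back at 11: selectivity is drawn from tin chelation instead of sterics. Heating 10 with Bu2SnO (toluene, azeotropic removal of water) gives the 2,3-O-dibutylstannylene acetal F8, in which the equatorial, allylic O3 is the activated oxygen; BzCl at 0 °C acylates O3 and aqueous work-up gives 11.

**Further compounds**

F1 | step 2 | (R)-2-phenyl-spiro[1,3-dioxolan-2-ylium-4,1'-cyclohexa-2',4'-dien]-6'-one cation (enantiomer of 4) | [O+]1=C(c2ccccc2)OC[C@@]13C=CC=CC3=O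
F2 | step 2 | (R)-(1-hydroxy-6-oxocyclohexa-2,4-dien-1-yl)methyl benzoate (enantiomer of 5) | O=C(OC[C@]1(O)C=CC=CC1=O)c1ccccc1
F3 | step 2 | [(1R,6S)-1,6-dihydroxycyclohexa-2,4-dien-1-yl]methyl benzoate (enantiomer of 6) | O=C(OC[C@]1(O)C=CC=C[C@@H]1O)c1ccccc1
F4 | step 4 | 2,3-epoxide of 8 with the epoxide oxygen cis to the C1–OH | O=C(OC[C@@]1(O)[C@H](O2)[C@H]2C=C[C@H]1OC(=O)c1ccccc1)c1ccccc1
F5 | step 4 | C3 epimer of 10 (3-OH trans to 2-OH) | O=C(OC[C@@]1(O)[C@H](O)[C@@H](O)C=C[C@H]1OC(=O)c1ccccc1)c1ccccc1
F6 | step 4 | 1,2-O-phenylboronate of F5 | O=C(OC[C@@]12OB(c3ccccc3)O[C@@H]1[C@@H](O)C=C[C@H]2OC(=O)c1ccccc1)c1ccccc1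
F7 | step 4 | 1,2-O-phenylboronate of 11 | O=C(OC[C@@]12OB(c3ccccc3)O[C@@H]1[C@H](OC(=O)c1ccccc1)C=C[C@H]2OC(=O)c1ccccc1)c1ccccc1
F8 | step 5 | 2,3-O-dibutylstannylene acetal of 10 | O=C(OC[C@@]1(O)[C@H](O2)[C@H](O[Sn]2(CCCC)CCCC)C=C[C@H]1OC(=O)c1ccccc1)c1ccccc1
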